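**Plan**
- Retrosynthesis: the dimethylpyran ring E is opened first (C8–C and O–CMe2 bonds, propargyl Claisen). The C7–O and C5–OMe bonds are then cut back to C–F, then the C6–prenyl bond, then the pyranone ring C at C3–C4 and O1–C8a, and last the oxepine ring D at its O–C(vinyl) and CH2–CH2 bonds.
- Enabling feature: in ring A, C8a carries the pyranone oxygen O1 ortho to C4a (which holds the C4 carbonyl), and C5 and C7 carry oxygen. Ring A plus C4 therefore maps onto 2,4,6-trifluorobenzoyl chloride (one ortho fluorine for ring closure, two fluorines as latent oxygens), while C2, C3 and ring B map onto a benzoxepinone whose single ketone α-CH2 becomes C3.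
- Forward order of rings: ring B is bought; ring D is closed by copper-catalysed O-vinylation; ring C is annulated together with ring A in one cycloaracylation; prenyl, propargyl ether and methoxy are then placed on ring A; ring E is closed last.
- Stereochemistry: the target has no stereocentre and no alkene capable of E/Z isomerism, so no stereocontrol is required.

Key step: step 6

Naming: flavone numbering is used for the polycycle (O1, C2, C3, C4 = pyranone ring C; C4a–C8a = ring A; C1′–C6′ = ring B on C2). "Oxepinoflavone" stands for 4′,5′-dimethoxyflavone in which C3 carries a CH2 bonded to a carbon that bears an exocyclic isopropylidene (=CMe2) and is bonded to the oxygen on C2′ (seven-membered oxepine ring D). Prenyl = 3-methylbut-2-en-1-yl.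
Handling: the aryl enol ether of ring D is acid-labile, so from 9 onward work-ups are kept neutral or basic and silica gel is deactivated with Et3N.

**Step 1**
Reactants: 1 3-methylbut-2-enal
Product: 3 2-bromo-3-methylbut-2-enal, via 2,3-dibromo-3-methylbutanal 2 (not isolated)
Conditions: Br2, CH2Cl2, 0 °C; then Et3N, 0 °C → rt
Reagents that add atoms: bromine, BrBr
Why: Bromination–dehydrobromination of an enal, in which bromine adds across the C=C bond and triethylamine removes the acidic α-hydrogen with loss of the tertiary β-bromide (E1cB), so that bromine stays on C2 only.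

**Step 2**
Reactants: 3 2-bromo-3-methylbut-2-enal
Product: 4 2-bromo-3-methylbut-2-en-1-ol
Conditions: NaBH4, CeCl3·7H2O, MeOH, 0 °C
Reagents that add atoms: none
Why: Luche reduction delivers hydride 1,2 to the aldehyde and leaves the alkene and the vinyl bromide untouched.

**Step 3**
Reactants: 4 2-bromo-3-methylbut-2-en-1-ol
Product: 5 1,2-dibromo-3-methylbut-2-ene
Conditions: PBr3, Et2O, 0 °C
Reagents that add atoms: phosphorus tribromide, BrP(Br)Br
Why: PBr3 bromination, in which the primary allylic alcohol becomes a phosphite ester that bromide displaces, the primary bromide on the tetrasubstituted alkene being the stable allylic isomer.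

**Step 4**
Reactants: 6 2-hydroxy-4,5-dimethoxyacetophenone; 5 1,2-dibromo-3-methylbut-2-ene
Product: 8 4-bromo-1-(2-hydroxy-4,5-dimethoxyphenyl)-5-methylhex-4-en-1-one, via acetophenone dilithium dianion 7 (not isolated)
Conditions: LiN(i-Pr)2 (2.2 equiv.), THF, −78 → −20 °C; then 5, −78 → 0 °C
Reagents that add atoms: none
Why: Dianion alkylation, in which the lithium phenoxide is inert in THF and the enolate carbon displaces the primary allylic bromide by SN2 while the vinyl bromide does not react.

**Step 5**
Reactants: 8 4-bromo-1-(2-hydroxy-4,5-dimethoxyphenyl)-5-methylhex-4-en-1-one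
Product: 9 7,8-dimethoxy-2-(propan-2-ylidene)-3,4-dihydro-1-benzoxepin-5(2H)-one
Conditions: CuI (10 mol%), 1,10-phenanthroline (20 mol%), Cs2CO3, toluene (0.01 M), 110 °C
Reagents that add atoms: none
Why: Intramolecular Ullmann-type O-vinylation, in which the phenoxide (the only anion that carbonate forms) binds copper, copper inserts into the vinyl C–Br bond and C–O reductive elimination gives the aryl vinyl ether, the ortho-acylbenzene unit holding the two ends close for the seven-membered closure.

**Step 6**
Reactants: 9 7,8-dimethoxy-2-(propan-2-ylidene)-3,4-dihydro-1-benzoxepin-5(2H)-one; 10 2,4,6-trifluorobenzoyl chloride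
Product: 13 5,7-difluoro oxepinoflavone, via benzoxepinone lithium enolate 11 (not isolated), via trifluorobenzoyl diketone lithium enolate 12 (not isolated)
Conditions: LiN(SiMe3)2 (2.2 equiv.), THF, −78 °C; 10, −78 → 0 °C; then DMF, 70 °C
Reagents that add atoms: none
Why: LiN(SiMe3)2 deprotonates C4 of 9, the only CH2 next to the ketone, and the lithium enolate 11 attacks the acid chloride through carbon (Claisen-type C-acylation) to make the flavone C3–C4 bond, the second equivalent of base turning the 1,3-diketone at once into its enolate 12. On warming in DMF the enolate oxygen on the ring B side adds to the fluorine-bearing carbon ortho to the new ketone and fluoride leaves (SNAr by addition–elimination), which makes the O1–C8a bond and closes the pyranone ring C in a six-membered 6-exo-type closure through a Meisenheimer intermediate stabilised by the ortho carbonyl and the two remaining fluorines. The closest known reaction type is the Grohe cycloaracylation, in which 2-fluorobenzoyl chlorides and ketone enolates or enamines give chromones and quinolones. No stereocentre is formed. The step needs C- over O-acylation, favoured by the lithium counterion in THF and by the excess of enolate and base, since an enol ester would itself pass its acyl group on to carbon, whereas the choice between the two ortho fluorines is moot because they are equivalent and the other diketone oxygen could only close a four-membered ring. Ring D and its enol ether meet nothing but base.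

**Step 7**
Reactants: 13 5,7-difluoro oxepinoflavone; 14 1-bromo-3-methylbut-2-ene (prenyl bromide)
Product: 16 5,7-difluoro-6-prenyl oxepinoflavone, via C6 arylmagnesium chloride 15 (not isolated)
Conditions: TMPMgCl·LiCl (TMP = 2,2,6,6-tetramethylpiperidin-1-yl; 1.3 equiv.), THF, −20 → 0 °C; then Li2CuCl4 (5 mol%), 14, −20 → 0 °C
Reagents that add atoms: none
Why: Directed magnesiation with the Knochel–Hauser base removes the most acidic ring hydrogen, H6 between the two fluorines, the arylmagnesium tolerates the chromone carbonyl, and Kochi-type copper-catalysed allylic substitution at the unhindered primary carbon of prenyl bromide (SN2) gives the linear prenyl group.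

**Step 8**
Reactants: 16 5,7-difluoro-6-prenyl oxepinoflavone; 17 2-methylbut-3-yn-2-ol
Product: 19 5-fluoro-7-(2-methylbut-3-yn-2-yloxy)-6-prenyl oxepinoflavone, via potassium 2-methylbut-3-yn-2-olate 18 (not isolated)
Conditions: 17 (1.5 equiv.), KN(SiMe3)2 (1.4 equiv.), 18-crown-6, THF, 0 °C; then 16, 0 °C → rt
Reagents that add atoms: none
Why: Nucleophilic aromatic substitution (SNAr), in which the crown-separated tertiary alkoxide attacks C7, whose fluorine is para to the C4 carbonyl and has only one bulky neighbour, in preference to C5, which is wedged between the peri carbonyl and the prenyl group.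

**Step 9**
Reactants: 19 5-fluoro-7-(2-methylbut-3-yn-2-yloxy)-6-prenyl oxepinoflavone
Product: 20 5-methoxy-7-(2-methylbut-3-yn-2-yloxy)-6-prenyl oxepinoflavone
Conditions: NaOMe (5 equiv.), MeOH–DMF, 70 °C
Reagents that add atoms: sodium methoxide, C[O-].[Na+]
Why: SNAr of the remaining fluorine at C5, activated by the ortho (peri) carbonyl, by the small methoxide ion, the quaternary propargylic ether offering no hydrogen through which base could isomerise the alkyne.

**Step 10**
Reactants: 20 5-methoxy-7-(2-methylbut-3-yn-2-yloxy)-6-prenyl oxepinoflavone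
Product: 24 target CNP0192589.0, via 8-allenyl cyclohexadienone 21 (not isolated), via 8-allenyl-7-hydroxy oxepinoflavone 22 (not isolated), via ortho-quinone methide 23 (not isolated)
Conditions: degassed o-xylene, 140 °C
Reagents that add atoms: none
Why: Aryl propargyl ether Claisen rearrangement, in which the [3,3] shift can be completed only at C8 because C6 is blocked by the prenyl group, and enolisation, a 1,5-hydrogen shift and an oxa-6π electrocyclisation then close the 2,2-dimethylpyran ring E.

**Compound list**
1 | 3-methylbut-2-enal | CC(C)=CC=O | starting material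
2 | 2,3-dibromo-3-methylbutanal (racemic) | CC(C)(Br)C(Br)C=O | intermediate (not isolated)
3 | 2-bromo-3-methylbut-2-enal | CC(C)=C(Br)C=O | intermediate
4 | 2-bromo-3-methylbut-2-en-1-ol | CC(C)=C(Br)CO | intermediate
5 | 1,2-dibromo-3-methylbut-2-ene | CC(C)=C(Br)CBr | intermediate
6 | 2-hydroxy-4,5-dimethoxyacetophenone | CC(=O)c1cc(OC)c(OC)cc1O | starting material
7 | acetophenone dilithium dianion (lithium phenoxide / lithium enolate of 6) | [Li+].[Li+].C=C([O-])c1cc(OC)c(OC)cc1[O-] | intermediate (not isolated)
8 | 4-bromo-1-(2-hydroxy-4,5-dimethoxyphenyl)-5-methylhex-4-en-1-one | CC(C)=C(Br)CCC(=O)c1cc(OC)c(OC)cc1O | intermediate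
9 | 7,8-dimethoxy-2-(propan-2-ylidene)-3,4-dihydro-1-benzoxepin-5(2H)-one | COc1cc2OC(=C(C)C)CCC(=O)c2cc1OC | intermediate
10 | 2,4,6-trifluorobenzoyl chloride | O=C(Cl)c1c(F)cc(F)cc1F | starting material
11 | benzoxepinone lithium enolate (C4–C5 enolate of 9) | [Li+].COc1cc2OC(=C(C)C)CC=C([O-])c2cc1OC | intermediate (not isolated)
12 | trifluorobenzoyl diketone lithium enolate (4-(2,4,6-trifluorobenzoyl) derivative of 9, enolate oxygen on C5) | [Li+].COc1cc2OC(=C(C)C)CC(C(=O)c3c(F)cc(F)cc3F)=C([O-])c2cc1OC | intermediate (not isolated)
13 | 5,7-difluoro oxepinoflavone (rings A–D) | COc1cc2c(cc1OC)-c1oc3cc(F)cc(F)c3c(=O)c1CC(=C(C)C)O2 | intermediate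
14 | 1-bromo-3-methylbut-2-ene (prenyl bromide) | CC(C)=CCBr | starting material
15 | C6 arylmagnesium chloride of 13 | COc1cc2c(cc1OC)-c1oc3cc(F)c([Mg]Cl)c(F)c3c(=O)c1CC(=C(C)C)O2 | intermediate (not isolated)
16 | 5,7-difluoro-6-prenyl oxepinoflavone | COc1cc2c(cc1OC)-c1oc3cc(F)c(CC=C(C)C)c(F)c3c(=O)c1CC(=C(C)C)O2 | intermediate
17 | 2-methylbut-3-yn-2-ol | CC(C)(O)C#C | starting material
18 | potassium 2-methylbut-3-yn-2-olate | [K+].CC(C)([O-])C#C | intermediate (not isolated)
19 | 5-fluoro-7-(2-methylbut-3-yn-2-yloxy)-6-prenyl oxepinoflavone | COc1cc2c(cc1OC)-c1oc3cc(OC(C)(C)C#C)c(CC=C(C)C)c(F)c3c(=O)c1CC(=C(C)C)O2 | intermediate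
20 | 5-methoxy-7-(2-methylbut-3-yn-2-yloxy)-6-prenyl oxepinoflavone | COc1cc2c(cc1OC)-c1oc3cc(OC(C)(C)C#C)c(CC=C(C)C)c(OC)c3c(=O)c1CC(=C(C)C)O2 | intermediate
21 | 8-allenyl cyclohexadienone (8-(3-methylbuta-1,2-dienyl)-7-oxo-7,8-dihydro form of ring A, racemic at C8) | COc1cc2OC(=C(C)C)CC3=C(c2cc1OC)OC1=C(C3=O)C(OC)=C(CC=C(C)C)C(=O)C1C=C=C(C)C | intermediate (not isolated)
22 | 8-allenyl-7-hydroxy oxepinoflavone (7-hydroxy-5-methoxy-8-(3-methylbuta-1,2-dienyl)-6-prenyl) | COc1cc2c(cc1OC)-c1oc3c(C=C=C(C)C)c(O)c(CC=C(C)C)c(OC)c3c(=O)c1CC(=C(C)C)O2 | intermediate (not isolated)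
23 | ortho-quinone methide (7-oxo-8-[(Z)-3-methylbut-2-enylidene] form of ring A) | COc1cc2OC(=C(C)C)CC3=C(c2cc1OC)OC1=C(C3=O)C(OC)=C(CC=C(C)C)C(=O)/C1=C\C=C(C)C | intermediate (not isolated)
24 | CNP0192589.0: 5-methoxy-6-prenyl oxepinoflavone with a 2,2-dimethyl-2H-pyran (ring E) fused through O at C7 and CH= at C8 | COc1cc2c(cc1OC)-c1oc3c4c(c(CC=C(C)C)c(OC)c3c(=O)c1CC(=C(C)C)O2)OC(C)(C)C=C4 | target

**Totals**
Total step count: 10.
Longest linear sequence: 10 steps (1 → 24 through steps 1–10; 6 joins at step 4).

**Steps most likely to fail**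

Step 5. Oxidative addition of copper into the tetrasubstituted vinyl bromide may be slow. Intermolecular etherification or a five-membered closure through the ketone enolate oxygen could then outrun the seven-membered ring closure. The fallback sets out from 8 and returns at 9, and it inverts the polarity of the vinyl partner. Miyaura borylation of 8 ([1,1′-bis(diphenylphosphino)ferrocene]PdCl2, bis(pinacolato)diboron, KOAc, dioxane, 80 °C) should give the alkenyl boronate 1-(2-hydroxy-4,5-dimethoxyphenyl)-5-methyl-4-(4,4,5,5-tetramethyl-1,3,2-dioxaborolan-2-yl)hex-4-en-1-one F1. An intramolecular Chan–Lam O-vinylation (Cu(OAc)2 20 mol%, pyridine, 4 Å molecular sieves, O2, CH2Cl2, rt, high dilution) should then close ring D to 9. These conditions are carbonate-free and at room temperature, so the ketone should not enolise.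

Step 7. Magnesiation may occur at C8 or at the doubly allylic CH2 of ring D instead of C6, or the prenyl unit may be delivered through its tertiary carbon. The fallback sets out from 9 and returns at 16, and it puts the prenyl group on the acid chloride before the key step. 1,3,5-Trifluorobenzene is lithiated (n-BuLi, THF, −78 °C) and alkylated with 14 (CuBr·SMe2 cat.) to 1,3,5-trifluoro-2-(3-methylbut-2-en-1-yl)benzene F2. A second lithiation between two fluorines and a CO2 quench should give 2,4,6-trifluoro-3-(3-methylbut-2-en-1-yl)benzoic acid F3. 1-Chloro-N,N,2-trimethylprop-1-en-1-amine converts it under neutral conditions into 2,4,6-trifluoro-3-(3-methylbut-2-en-1-yl)benzoyl chloride F4. Cycloaracylation of 9 with F4 under the conditions of step 6 should close ring C preferentially at the fluorine flanked by hydrogen rather than at the one next to the prenyl group, which gives 16 directly; any 8-prenyl isomer would be removed by chromatography.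

Step 8. Attack of the tertiary alkoxide next to the prenyl group may be sluggish. Substitution at C5, or base-induced migration of the exocyclic double bond of ring D into the ring, could then compete. The fallback sets out from 16 and returns at 19; it brings in the C7 oxygen with a small primary alkoxide and builds the tertiary ether on the phenol. 2-(Methylsulfonyl)ethanol and NaH in DMF (0 °C → rt) should give 5-fluoro-7-[2-(methylsulfonyl)ethoxy]-6-prenyl oxepinoflavone F5. This loses methyl vinyl sulfone in the same flask to give 5-fluoro-7-hydroxy-6-prenyl oxepinoflavone F6. Copper-catalysed propargylation of F6 with 3-chloro-3-methylbut-1-yne (CuCl2 cat., DBU, MeCN, 0 °C) should then give 19.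

**Further compounds**
F1 | step 5 | 1-(2-hydroxy-4,5-dimethoxyphenyl)-5-methyl-4-(4,4,5,5-tetramethyl-1,3,2-dioxaborolan-2-yl)hex-4-en-1-one | CC(C)=C(CCC(=O)c1cc(OC)c(OC)cc1O)B1OC(C)(C)C(C)(C)O1
F2 | step 7 | 1,3,5-trifluoro-2-(3-methylbut-2-en-1-yl)benzene | CC(C)=CCc1c(F)cc(F)cc1F
F3 | step 7 | 2,4,6-trifluoro-3-(3-methylbut-2-en-1-yl)benzoic acid | CC(C)=CCc1c(F)cc(F)c(C(=O)O)c1F
F4 | step 7 | 2,4,6-trifluoro-3-(3-methylbut-2-en-1-yl)benzoyl chloride | CC(C)=CCc1c(F)cc(F)c(C(=O)Cl)c1F
F5 | step 8 | 5-fluoro-7-[2-(methylsulfonyl)ethoxy]-6-prenyl oxepinoflavone | COc1cc2c(cc1OC)-c1oc3cc(OCCS(C)(=O)=O)c(CC=C(C)C)c(F)c3c(=O)c1CC(=C(C)C)O2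
F6 | step 8 | 5-fluoro-7-hydroxy-6-prenyl oxepinoflavone | COc1cc2c(cc1OC)-c1oc3cc(O)c(CC=C(C)C)c(F)c3c(=O)c1CC(=C(C)C)O2
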